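**Retrosynthetic overview**

1. Feature: in the chroman-4-one unit, ring C ties ring A to the quaternary C2 (which carries the 4-hydroxyphenyl group and kaempferol C8) through O1–C8a on one side and C3–C4–C4a on the other. Without the C3/C4 oxygens this is a 2,2-diaryl-2H-chromene.
2. Endgame: the furan hemiketal (kaempferol O7–C3) opens to the 3,4-dione, which comes from the cis-3,4-diol and that from the chromene C3=C4 bond.
3. Key disconnection: O1–C2 and C4–C4a of the chromene, back to a racemic diaryl propargylic alcohol and 3,5-bis(benzyloxy)phenol (etherification, [3,3] shift, 1,5-hydrogen shift, oxa-6π closure under a chiral Brønsted acid; sets C2).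
4. The propargylic alcohol comes from a diaryl ketone and ethynylmagnesium bromide; the ketone from 8-iodo-tetra-O-benzylkaempferol, 4-(benzyloxy)phenylboronic acid and CO; the iodide from kaempferol.
5. Ring order: the flavonol rings arrive with kaempferol, ring C forms in step 5, and the dihydrofuran hemiketal ring forms in step 8.

Key step: step 5

Remark: 3,5-bis(benzyloxy)phenol is taken as a purchasable compound. Unlabelled locants (O1, C2, C3, C4, C4a, C8a) refer to the chroman unit that carries ring A; kaempferol locants refer to the flavonol unit.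

**Route**

Step 1
Reactants: 1 kaempferol
Product: 2 3,5,7-tris(benzyloxy)-2-[4-(benzyloxy)phenyl]-4H-chromen-4-one (tetra-O-benzylkaempferol)
Conditions: BnBr (6 equiv), K2CO3 (8 equiv), DMF, 70 °C
Reagents that add atoms: benzyl bromide, BrCc1ccccc1
Why: Williamson O-alkylation (SN2) of all four hydroxyls; the chelated 5-OH reacts last and is driven by excess halide and heat, and capping it is what later steers halogenation to C8.

Step 2
Reactants: 2 tetra-O-benzylkaempferol
Product: 3 8-iodo-3,5,7-tris(benzyloxy)-2-[4-(benzyloxy)phenyl]-4H-chromen-4-one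
Conditions: NIS (1.1 equiv), TFA (0.2 equiv), MeCN/CH2Cl2, 0 °C to rt, dark
Reagents that add atoms: N-iodosuccinimide, O=C1CCC(=O)N1I
Why: Electrophilic aromatic iodination of the only strongly activated ring; in 5,7-dialkoxyflavones without a free 5-OH, C8 (ortho to the 7-alkoxy group and O1, para to the 5-alkoxy group) is expected to react ahead of C6, which is flanked by two benzyloxy groups, and ring B is deactivated by conjugation to the pyrone.

Step 3
Reactants: 3 8-iodo-tetra-O-benzylkaempferol; 4 4-(benzyloxy)phenylboronic acid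
Product: 5 8-[4-(benzyloxy)benzoyl]-3,5,7-tris(benzyloxy)-2-[4-(benzyloxy)phenyl]-4H-chromen-4-one
Conditions: CO (4 bar), (IPr)PdCl2(3-chloropyridine) (3 mol%; IPr = 1,3-bis(2,6-diisopropylphenyl)imidazol-2-ylidene), Cs2CO3 (3 equiv), chlorobenzene, 80 °C
Reagents that add atoms: carbon monoxide, [C-]#[O+]
Why: Carbonylative Suzuki–Miyaura coupling (oxidative addition, CO insertion to the aroyl–palladium species, transmetalation, reductive elimination), for which a bulky N-heterocyclic carbene ligand is the established answer to di-ortho-substituted aryl iodides; benzyl ethers and the pyrone are inert.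

Step 4
Reactants: 5 diaryl ketone; 6 ethynylmagnesium bromide
Product: 7 rac-1-[4-(benzyloxy)phenyl]-1-{3,5,7-tris(benzyloxy)-2-[4-(benzyloxy)phenyl]-4-oxo-4H-chromen-8-yl}prop-2-yn-1-ol
Conditions: HC≡CMgBr (0.5 M in THF, 3 equiv), THF, 0 °C to rt; aq. NH4Cl
Reagents that add atoms: none
Why: 1,2-Addition of a slim sp-carbon Grignard reagent to the diaryl ketone, which is far more electrophilic than the vinylogous-ester pyrone carbonyl (whose C2 is fully substituted); the carbinol centre forms racemic, which is immaterial because it is ionized in step 5.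

Step 5
Reactants: 7 racemic propargylic alcohol; 8 3,5-bis(benzyloxy)phenol
Product: 12 (R)-5,7-bis(benzyloxy)-2-[4-(benzyloxy)phenyl]-2-{3,5,7-tris(benzyloxy)-2-[4-(benzyloxy)phenyl]-4-oxo-4H-chromen-8-yl}-2H-chromene, via propargyl aryl ether 9 (not isolated), via ortho-allenylphenol 10 (not isolated), via ortho-quinone methide dienone 11 (not isolated)
Conditions: (R)-3,3'-bis(2,4,6-triisopropylphenyl)-1,1'-binaphthyl-2,2'-diyl N-triflylphosphoramide (10 mol%), 5 Å MS, toluene, 0 °C to rt, dark; then Et3N
Reagents that add atoms: none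
Why: Proposed new method: the acid ionizes the doubly aryl-stabilized tertiary alcohol 7 to an ion-paired propargyl/allenyl cation that phenol 8 captures at oxygen to give ether 9; a charge-accelerated aryl propargyl ether Claisen [3,3] shift (new C4–C4a bond) and enolization give allenylphenol 10, which direct ortho C-attack at the alkyne terminus would also give, and a 1,5-hydrogen shift from the phenolic OH to the central allene carbon gives the 1-oxatriene 11. Ring C, the only ring formed, closes by thermal disrotatory oxa-6π electrocyclization of 11 (new O1–C2 bond). The closest known reaction type is the racemic Brønsted-acid condensation of 1,1-diarylprop-2-yn-1-ols with phenols and naphthols to 2,2-diaryl-2H-chromenes, together with chiral-phosphate-controlled additions to hydrogen-bonded ortho-quinone methides. The single new stereocentre C2 is set in the ring closure: the chiral anion, hydrogen-bonded to the dienone oxygen of 11 or ion-paired with its O-protonated form, is expected to favour one helical sense of the s-cis,s-cis oxatriene and so one face of the diaryl terminus; the sense of induction cannot be predicted, so the catalyst antipode that delivers the (R)-chromene is the one to be used. The step needs ortho-carbon over para-carbon selectivity in the phenol and capture of the cation ahead of Meyer–Schuster rearrangement: the O-bound ether can deliver the alkyne terminus only to an ortho carbon, the two ortho carbons of symmetric 8 are equivalent, and the sieves remove the water that the Meyer–Schuster path needs. The large steric difference between the di-ortho-substituted flavonol-8-yl group and the para-benzyloxyphenyl group is what should let the catalyst tell the two faces of C2 apart, and quenching with base at full conversion and exclusion of light guard against racemization by reversible O1–C2 opening.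

Step 6
Reactants: 12 (R)-chromene
Product: 13 (2R)-5,7-bis(benzyloxy)-2-[4-(benzyloxy)phenyl]-2-{3,5,7-tris(benzyloxy)-2-[4-(benzyloxy)phenyl]-4-oxo-4H-chromen-8-yl}chromane-3,4-diol (3,4-cis; both cis diastereomers carried on)
Conditions: OsO4 (5 mol%), NMO (3 equiv), THF/t-BuOH/H2O, rt, dark
Reagents that add atoms: N-methylmorpholine N-oxide, C[N+]1([O-])CCOCC1; water, O; osmium tetroxide (catalytic oxygen carrier), O=[Os](=O)(=O)=O
Why: Upjohn syn-dihydroxylation ([3+2] addition of OsO4) of the electron-rich cis-styrenyl C3=C4 bond, while the tetrasubstituted electron-poor flavonol C2=C3 bond is untouched; the face of attack is irrelevant because both carbinol carbons become carbonyls, and C2 is not affected.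

Step 7
Reactants: 13 cis-3,4-diol
Product: 15 (2R)-5,7-bis(benzyloxy)-2-[4-(benzyloxy)phenyl]-2-{3,5,7-tris(benzyloxy)-2-[4-(benzyloxy)phenyl]-4-oxo-4H-chromen-8-yl}chromane-3,4-dione, via 3-hydroxychroman-4-one ketol 14 (not isolated)
Conditions: IBX (4 equiv), DMSO, rt to 45 °C, dark
Reagents that add atoms: none
Why: 2-Iodoxybenzoic acid oxidation of a 1,2-diol to the 1,2-dione, a reagent that oxidizes vicinal diols without cleaving the C–C bond; the benzylic C4 carbinol should go first and the hindered C3 carbinol second, and C2 is quaternary so it cannot epimerize.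

Step 8
Reactants: 15 heptabenzyl 3,4-dione
Product: 17 CNP0314633.1 (2R,3S cis-fused hemiketal), via open heptaphenol 3,4-dione 16 (not isolated)
Conditions: H2 (1 atm), Pd(OH)2/C, THF/EtOAc, rt, dark
Reagents that add atoms: none
Why: Catalytic hydrogenolysis of the seven benzyl ethers; the freed kaempferol 7-OH adds to the activated C3 ketone (5-exo-trig hemiketalization, thermodynamic control), and since the dihydrofuran ring can only be cis-fused to ring C, the (R) centre at C2 dictates (S) at C3.

**Compound list**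

1 | kaempferol | O=c1c(O)c(-c2ccc(O)cc2)oc2cc(O)cc(O)c12 | starting material
2 | 3,5,7-tris(benzyloxy)-2-[4-(benzyloxy)phenyl]-4H-chromen-4-one | O=c1c(OCc9ccccc9)c(-c2ccc(OCc9ccccc9)cc2)oc2cc(OCc9ccccc9)cc(OCc9ccccc9)c12 | intermediate
3 | 8-iodo-3,5,7-tris(benzyloxy)-2-[4-(benzyloxy)phenyl]-4H-chromen-4-one | O=c1c(OCc9ccccc9)c(-c2ccc(OCc9ccccc9)cc2)oc2c(I)c(OCc9ccccc9)cc(OCc9ccccc9)c12 | intermediate
4 | 4-(benzyloxy)phenylboronic acid | OB(O)c1ccc(OCc2ccccc2)cc1 | starting material
5 | 8-[4-(benzyloxy)benzoyl]-3,5,7-tris(benzyloxy)-2-[4-(benzyloxy)phenyl]-4H-chromen-4-one | O=C(c1ccc(OCc9ccccc9)cc1)c1c(OCc9ccccc9)cc(OCc9ccccc9)c2c(=O)c(OCc9ccccc9)c(-c3ccc(OCc9ccccc9)cc3)oc12 | intermediate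
6 | ethynylmagnesium bromide | C#C[Mg]Br | starting material
7 | rac-1-[4-(benzyloxy)phenyl]-1-(tetra-O-benzylkaempferol-8-yl)prop-2-yn-1-ol | C#CC(O)(c1ccc(OCc9ccccc9)cc1)c1c(OCc9ccccc9)cc(OCc9ccccc9)c2c(=O)c(OCc9ccccc9)c(-c3ccc(OCc9ccccc9)cc3)oc12 | intermediate
8 | 3,5-bis(benzyloxy)phenol | Oc1cc(OCc9ccccc9)cc(OCc9ccccc9)c1 | starting material
9 | 3,5-bis(benzyloxy)phenyl ether of 7 (propargylic centre unspecified) | C#CC(Oc1cc(OCc9ccccc9)cc(OCc9ccccc9)c1)(c1ccc(OCc9ccccc9)cc1)c1c(OCc9ccccc9)cc(OCc9ccccc9)c2c(=O)c(OCc9ccccc9)c(-c3ccc(OCc9ccccc9)cc3)oc12 | intermediate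
10 | 3,5-bis(benzyloxy)-2-[3-(4-benzyloxyphenyl)-3-(tetra-O-benzylkaempferol-8-yl)propa-1,2-dienyl]phenol (allene axis unspecified) | Oc1cc(OCc9ccccc9)cc(OCc9ccccc9)c1C=C=C(c1ccc(OCc9ccccc9)cc1)c1c(OCc9ccccc9)cc(OCc9ccccc9)c2c(=O)c(OCc9ccccc9)c(-c3ccc(OCc9ccccc9)cc3)oc12 | intermediate
11 | 3,5-bis(benzyloxy)-6-[3-(4-benzyloxyphenyl)-3-(tetra-O-benzylkaempferol-8-yl)prop-2-enylidene]cyclohexa-2,4-dien-1-one (double-bond geometry unspecified) | O=C1C=C(OCc9ccccc9)C=C(OCc9ccccc9)C1=CC=C(c1ccc(OCc9ccccc9)cc1)c1c(OCc9ccccc9)cc(OCc9ccccc9)c2c(=O)c(OCc9ccccc9)c(-c3ccc(OCc9ccccc9)cc3)oc12 | intermediate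
12 | (R)-5,7-bis(benzyloxy)-2-[4-(benzyloxy)phenyl]-2-(tetra-O-benzylkaempferol-8-yl)-2H-chromene | c1(OCc9ccccc9)cc(OCc9ccccc9)cc2c1C=C[C@@](c3ccc(OCc9ccccc9)cc3)(c3c(OCc9ccccc9)cc(OCc9ccccc9)c4c(=O)c(OCc9ccccc9)c(-c5ccc(OCc9ccccc9)cc5)oc34)O2 | intermediate
13 | (2R)-5,7-bis(benzyloxy)-2-[4-(benzyloxy)phenyl]-2-(tetra-O-benzylkaempferol-8-yl)chromane-3,4-diol (3,4-cis, C3/C4 face unspecified) | c1(OCc9ccccc9)cc(OCc9ccccc9)cc2c1C(O)C(O)[C@@](c3ccc(OCc9ccccc9)cc3)(c3c(OCc9ccccc9)cc(OCc9ccccc9)c4c(=O)c(OCc9ccccc9)c(-c5ccc(OCc9ccccc9)cc5)oc34)O2 | intermediate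
14 | (2R)-5,7-bis(benzyloxy)-2-[4-(benzyloxy)phenyl]-3-hydroxy-2-(tetra-O-benzylkaempferol-8-yl)chroman-4-one (C3 unspecified) | c1(OCc9ccccc9)cc(OCc9ccccc9)cc2c1C(=O)C(O)[C@@](c3ccc(OCc9ccccc9)cc3)(c3c(OCc9ccccc9)cc(OCc9ccccc9)c4c(=O)c(OCc9ccccc9)c(-c5ccc(OCc9ccccc9)cc5)oc34)O2 | intermediate
15 | (2R)-5,7-bis(benzyloxy)-2-[4-(benzyloxy)phenyl]-2-(tetra-O-benzylkaempferol-8-yl)chromane-3,4-dione | c1(OCc9ccccc9)cc(OCc9ccccc9)cc2c1C(=O)C(=O)[C@@](c3ccc(OCc9ccccc9)cc3)(c3c(OCc9ccccc9)cc(OCc9ccccc9)c4c(=O)c(OCc9ccccc9)c(-c5ccc(OCc9ccccc9)cc5)oc34)O2 | intermediate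
16 | (2R)-5,7-dihydroxy-2-(4-hydroxyphenyl)-2-(kaempferol-8-yl)chromane-3,4-dione | Oc1cc(O)cc2c1C(=O)C(=O)[C@@](c1ccc(O)cc1)(c1c(O)cc(O)c3c(=O)c(O)c(-c4ccc(O)cc4)oc13)O2 | intermediate
17 | CNP0314633.1, the (2R,3S) hemiketal in which kaempferol O7 is bonded to C3 (bearing OH) and kaempferol C8 to C2 of the 5,7-dihydroxy-2-(4-hydroxyphenyl)chroman-4-one unit | O=C1c2c(O)cc(O)cc2O[C@]2(c3ccc(O)cc3)c3c(cc(O)c4c(=O)c(O)c(-c5ccc(O)cc5)oc34)O[C@]12O | target

**Totals**

Total step count: 8. Longest linear sequence: 8 steps (1 to 17).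

**Steps most likely to fail**

Step 5 (key step, proposed method). The chiral anion may discriminate poorly between the two helical senses of the ring closure, or the product may racemize by acid- or light-induced reversible O1–C2 opening; Meyer–Schuster rearrangement of 7 or para C-alkylation of the phenol may also compete. Fallback: from 7 and 8, the known racemic condensation (PPTS cat., 4 Å MS, 1,2-dichloroethane, 60 °C) should give the racemic chromene F1. This is resolved in the dark by preparative chromatography on a chiral stationary phase (amylose tris(3,5-dimethylphenylcarbamate)), and the (R) enantiomer rejoins the route at 12. The unwanted antipode can be racemized by brief irradiation and resubmitted.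

Step 8. The 1,2-dicarbonyl may be over-reduced by hydrogen before the hemiketal closes, or the doubly benzylic C2–O1 bond may undergo hydrogenolysis. Fallback: from 15, non-reductive Lewis-acid dealkylation (BCl3, pentamethylbenzene as benzyl-cation scavenger, CH2Cl2, −78 °C; MeOH quench), so that no reductant meets the dione. This passes through 16 and rejoins at 17; no compound outside the list is formed (F0).

Step 3. Direct biaryl coupling without CO uptake, or protodeiodination, may win at the di-ortho-substituted C8 because CO insertion and transmetalation are slow there. Fallback: from 3, iodine–magnesium exchange (iPrMgCl·LiCl, THF, −40 °C) should give the 8-chloromagnesio flavonol F2, which adds to 4-(benzyloxy)benzaldehyde to give the racemic diarylmethanol F3. Oxidation of the doubly benzylic alcohol (MnO2, CH2Cl2, rt) then rejoins the route at 5.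

**Further compounds**

F1 | step 5 | racemic 5,7-bis(benzyloxy)-2-[4-(benzyloxy)phenyl]-2-(tetra-O-benzylkaempferol-8-yl)-2H-chromene | c1(OCc9ccccc9)cc(OCc9ccccc9)cc2c1C=CC(c3ccc(OCc9ccccc9)cc3)(c3c(OCc9ccccc9)cc(OCc9ccccc9)c4c(=O)c(OCc9ccccc9)c(-c5ccc(OCc9ccccc9)cc5)oc34)O2
F0 | step 8 | none | none
F2 | step 3 | 8-(chloromagnesio)-3,5,7-tris(benzyloxy)-2-[4-(benzyloxy)phenyl]-4H-chromen-4-one | Cl[Mg]c1c(OCc9ccccc9)cc(OCc9ccccc9)c2c(=O)c(OCc9ccccc9)c(-c3ccc(OCc9ccccc9)cc3)oc12
F3 | step 3 | rac-8-{[4-(benzyloxy)phenyl](hydroxy)methyl}-3,5,7-tris(benzyloxy)-2-[4-(benzyloxy)phenyl]-4H-chromen-4-one | OC(c1ccc(OCc9ccccc9)cc1)c1c(OCc9ccccc9)cc(OCc9ccccc9)c2c(=O)c(OCc9ccccc9)c(-c3ccc(OCc9ccccc9)cc3)oc12
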